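**Strategy.** Everything rests on cutting the C2–C3 bond of the dihydrofuran ring of the 2,3-dihydrobenzofuran. The key step exploits that C2 is both benzylic and bound to the ring oxygen O1. In the open precursor it is the OCH2Ar carbon of an aryl benzyl ether, whose C–H bond is doubly activated and lies 1,5 to C3, the diazo carbon of an aryl diazoacetate on C3a. One carbene C–H insertion catalysed by the chiral dirhodium carboxylate Rh2(R-PTTL)4 closes the oxygen ring, forms C2–C3 and sets C2; C3 is then equilibrated to trans. The C5 formyl group, carried from 5-iodovanillin, receives the diarylpropanediol arm by an Evans syn aldol; hydride reduction and hydrogenolysis finish.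

Key step: step 3

Assumption: Rh2(R-PTTL)4, dirhodium tetrakis[N-phthaloyl-(R)-tert-leucinate], is taken to deliver the 2S configuration, by analogy with the sense of induction of this ligand family in 2-aryl-2,3-dihydrobenzofuran formation; should the sense prove opposite, the S-configured catalyst is used.

Step 1
Reactants: 1 5-iodovanillin (4-hydroxy-3-iodo-5-methoxybenzaldehyde); 2 4-(benzyloxy)-3-methoxybenzyl alcohol
Product: 3 4-{[4-(benzyloxy)-3-methoxybenzyl]oxy}-3-iodo-5-methoxybenzaldehyde
Conditions: PPh3, DIAD, THF, 0 °C to rt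
Reagents that add atoms: none
Why: Mitsunobu etherification, in which the acidic phenol of 1 (acidified by the para formyl and ortho iodo groups) is alkylated by the alkoxyphosphonium ion of the primary benzylic alcohol 2 under neutral conditions that leave aldehyde and iodide untouched; no stereocentre is formed.

Step 2
Reactants: 3 the iodo ether aldehyde; 4 ethyl diazoacetate
Product: 5 ethyl 2-diazo-2-(2-{[4-(benzyloxy)-3-methoxybenzyl]oxy}-5-formyl-3-methoxyphenyl)acetate
Conditions: Pd(PPh3)4 (5 mol %), Ag2CO3 (0.5 equiv), Et3N (1.3 equiv), toluene, rt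
Reagents that add atoms: none
Why: Palladium-catalysed cross-coupling of an aryl iodide with the C–H bond of a diazoacetate (oxidative addition of zerovalent palladium into C–I, silver-assisted iodide abstraction, palladation of the deprotonated diazo carbon, reductive elimination), which should keep the diazo group intact at room temperature and leave the aldehyde and ethers alone.

Step 3
Reactants: 5 the aryl diazoacetate
Product: 6 ethyl (2S,3R)-2-[4-(benzyloxy)-3-methoxyphenyl]-5-formyl-7-methoxy-2,3-dihydro-1-benzofuran-3-carboxylate (cis)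
Conditions: Rh2(R-PTTL)4 (2 mol %), toluene, −78 to −40 °C, slow addition of 5 at high dilution
Reagents that add atoms: none
Why: Rh2(R-PTTL)4 converts the diazo ester into a rhodium-bound donor/acceptor carbene at C3, which inserts into one of the two enantiotopic C–H bonds of the OCH2Ar carbon through a concerted, asynchronous, hydride-transfer-like three-centre transition state and so forms the C2–C3 bond. The closest known reaction type is the enantioselective intramolecular 1,5 C–H insertion of ortho-(benzyloxy)aryl diazoacetates under chiral Rh2(O2CR)4-type catalysis, which gives cis-2-aryl-2,3-dihydrobenzofuran-3-carboxylates. The dihydrofuran ring, the only ring formed, is closed by this 1,5-insertion through a five-membered cyclic transition state. C2 is set by the chiral carboxylate ligands, which select one enantiotopic hydrogen, and C3 is set cis to it kinetically in the same transition state and is corrected in step 4. The step needs chemoselectivity for this C–H bond over capture of the carbene by the formyl oxygen, carbene dimerisation and attack on the remote benzyl protecting group; this should be secured by the five-membered intramolecular geometry, the activation of the C–H bond by the adjacent oxygen and the electron-rich aryl group, high dilution and low temperature.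

Step 4
Reactants: 6 the cis ester aldehyde
Product: 7 ethyl (2S,3S)-2-[4-(benzyloxy)-3-methoxyphenyl]-5-formyl-7-methoxy-2,3-dihydro-1-benzofuran-3-carboxylate (trans)
Conditions: NaOEt (0.2 equiv), EtOH/THF, 0 °C to rt
Reagents that add atoms: none
Why: Thermodynamic epimerisation through the C3 ester enolate, which should favour the trans isomer with aryl and ester on opposite faces while the non-enolisable C2 keeps its configuration and the non-enolisable aldehyde survives catalytic ethoxide.

Step 5
Reactants: 8 [4-(benzyloxy)-3-methoxyphenyl]acetic acid; 9 (S)-4-benzyl-1,3-oxazolidin-2-one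
Product: 11 (4S)-4-benzyl-3-{[4-(benzyloxy)-3-methoxyphenyl]acetyl}-1,3-oxazolidin-2-one, via mixed pivalic anhydride 10 (not isolated)
Conditions: pivaloyl chloride, Et3N, THF, −20 °C; then 9, LiCl, rt
Reagents that add atoms: none
Why: N-acylation of the oxazolidinone through the mixed pivalic anhydride with LiCl/Et3N activation (standard loading of an Evans auxiliary), in which the stereocentre of 9 is not touched.

Step 6
Reactants: 11 the arylacetyl oxazolidinone; 7 the trans ester aldehyde
Product: 14 ethyl (2S,3S)-2-[4-(benzyloxy)-3-methoxyphenyl]-5-{(1S,2S)-3-[(4S)-4-benzyl-2-oxo-1,3-oxazolidin-3-yl]-2-[4-(benzyloxy)-3-methoxyphenyl]-1-hydroxy-3-oxopropyl}-7-methoxy-2,3-dihydro-1-benzofuran-3-carboxylate, via dibutylboron Z-enolate 12 (not isolated), via dibutylboron aldolate 13 (not isolated)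
Conditions: Bu2BOTf, iPr2NEt, CH2Cl2, 0 °C; then 7, −78 to 0 °C; then pH 7 buffer, MeOH, H2O2, 0 °C
Reagents that add atoms: none
Why: Evans syn aldol, in which soft enolisation gives the boron Z-enolate that adds to the aldehyde through a closed Zimmerman–Traxler chair with the auxiliary benzyl group shielding one enolate face, setting the carbinol centre and the α-aryl centre syn (1S,2S in 14) while the remote ring stereocentres exert no influence and the ethyl ester is inert.

Step 7
Reactants: 14 the aldol adduct
Product: 15 (1S,2R)-1-{(2S,3R)-2-[4-(benzyloxy)-3-methoxyphenyl]-3-(hydroxymethyl)-7-methoxy-2,3-dihydro-1-benzofuran-5-yl}-2-[4-(benzyloxy)-3-methoxyphenyl]propane-1,3-diol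
Conditions: LiBH4 (excess), MeOH (4 equiv), THF, 0 °C to rt
Reagents that add atoms: none
Why: Reductive cleavage of the N-acyl oxazolidinone and reduction of the C3 ethyl ester by LiBH4 should give both primary alcohols in one operation, hydride attack on the exocyclic imide carbonyl being faster than enolisation so that no stereocentre changes (the descriptors at two centres change only through priority), and the benzyl ethers are inert.

Step 8
Reactants: 15 the dibenzyl triol
Product: 16 (1S,2R)-1-[(2S,3R)-2-(4-hydroxy-3-methoxyphenyl)-3-(hydroxymethyl)-7-methoxy-2,3-dihydro-1-benzofuran-5-yl]-2-(4-hydroxy-3-methoxyphenyl)propane-1,3-diol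
Conditions: H2 (1 atm), 10% Pd/C, EtOAc/EtOH, rt, stopped after uptake of two equivalents
Reagents that add atoms: none
Why: Catalytic hydrogenolysis of the two aryl benzyl ethers, which under neutral conditions should cleave well before the secondary benzylic alcohol and the cyclic benzylic C2–O1 ether are attacked.

**Compound list**

1 | 5-iodovanillin (4-hydroxy-3-iodo-5-methoxybenzaldehyde) | COc1cc(C=O)cc(I)c1O | starting material
2 | 4-(benzyloxy)-3-methoxybenzyl alcohol | COc1cc(CO)ccc1OCc1ccccc1 | starting material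
3 | 4-{[4-(benzyloxy)-3-methoxybenzyl]oxy}-3-iodo-5-methoxybenzaldehyde | COc1cc(C=O)cc(I)c1OCc1ccc(OCc2ccccc2)c(OC)c1 | intermediate
4 | ethyl diazoacetate | CCOC(=O)C=[N+]=[N-] | starting material
5 | ethyl 2-diazo-2-(2-{[4-(benzyloxy)-3-methoxybenzyl]oxy}-5-formyl-3-methoxyphenyl)acetate | CCOC(=O)C(=[N+]=[N-])c1cc(C=O)cc(OC)c1OCc1ccc(OCc2ccccc2)c(OC)c1 | intermediate
6 | ethyl (2S,3R)-2-[4-(benzyloxy)-3-methoxyphenyl]-5-formyl-7-methoxy-2,3-dihydro-1-benzofuran-3-carboxylate (cis) | COc1cc([C@H]2Oc3c(OC)cc(C=O)cc3[C@H]2C(=O)OCC)ccc1OCc1ccccc1 | intermediate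
7 | ethyl (2S,3S)-2-[4-(benzyloxy)-3-methoxyphenyl]-5-formyl-7-methoxy-2,3-dihydro-1-benzofuran-3-carboxylate (trans) | COc1cc([C@H]2Oc3c(OC)cc(C=O)cc3[C@@H]2C(=O)OCC)ccc1OCc1ccccc1 | intermediate
8 | [4-(benzyloxy)-3-methoxyphenyl]acetic acid | COc1cc(CC(=O)O)ccc1OCc1ccccc1 | starting material
9 | (S)-4-benzyl-1,3-oxazolidin-2-one | O=C1N[C@@H](Cc2ccccc2)CO1 | starting material
10 | mixed pivalic anhydride of 8 (not isolated) | COc1cc(CC(=O)OC(=O)C(C)(C)C)ccc1OCc1ccccc1 | intermediate
11 | (4S)-4-benzyl-3-{[4-(benzyloxy)-3-methoxyphenyl]acetyl}-1,3-oxazolidin-2-one | COc1cc(CC(=O)N2C(=O)OC[C@@H]2Cc2ccccc2)ccc1OCc1ccccc1 | intermediate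
12 | dibutylboron Z-enolate of 11 (not isolated) | CCCCB(CCCC)O/C(=C\c1ccc(OCc2ccccc2)c(OC)c1)N1C(=O)OC[C@@H]1Cc1ccccc1 | intermediate
13 | dibutylboron aldolate of 14 (not isolated) | COc1cc([C@H]2Oc3c(OC)cc([C@@H](OB(CCCC)CCCC)[C@@H](C(=O)N4C(=O)OC[C@@H]4Cc4ccccc4)c4ccc(OCc5ccccc5)c(OC)c4)cc3[C@@H]2C(=O)OCC)ccc1OCc1ccccc1 | intermediate
14 | ethyl (2S,3S)-2-[4-(benzyloxy)-3-methoxyphenyl]-5-{(1S,2S)-3-[(4S)-4-benzyl-2-oxo-1,3-oxazolidin-3-yl]-2-[4-(benzyloxy)-3-methoxyphenyl]-1-hydroxy-3-oxopropyl}-7-methoxy-2,3-dihydro-1-benzofuran-3-carboxylate | COc1cc([C@H]2Oc3c(OC)cc([C@@H](O)[C@@H](C(=O)N4C(=O)OC[C@@H]4Cc4ccccc4)c4ccc(OCc5ccccc5)c(OC)c4)cc3[C@@H]2C(=O)OCC)ccc1OCc1ccccc1 | intermediate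
15 | (1S,2R)-1-{(2S,3R)-2-[4-(benzyloxy)-3-methoxyphenyl]-3-(hydroxymethyl)-7-methoxy-2,3-dihydro-1-benzofuran-5-yl}-2-[4-(benzyloxy)-3-methoxyphenyl]propane-1,3-diol | COc1cc([C@H]2Oc3c(OC)cc([C@@H](O)[C@@H](CO)c4ccc(OCc5ccccc5)c(OC)c4)cc3[C@@H]2CO)ccc1OCc1ccccc1 | intermediate
16 | (1S,2R)-1-[(2S,3R)-2-(4-hydroxy-3-methoxyphenyl)-3-(hydroxymethyl)-7-methoxy-2,3-dihydro-1-benzofuran-5-yl]-2-(4-hydroxy-3-methoxyphenyl)propane-1,3-diol (CNP0294468.1) | COc1cc([C@H]2Oc3c(OC)cc([C@@H](O)[C@@H](CO)c4ccc(O)c(OC)c4)cc3[C@@H]2CO)ccc1O | target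

**Step count and risks**

Total step count: 8. Longest linear sequence: 7 (steps 1, 2, 3, 4, 6, 7, 8); step 5 is the one-step side branch.

Steps most likely to fail:

Step 3. The rhodium carbene may be captured by the Lewis-basic formyl oxygen (carbonyl ylide formation) in competition with C–H insertion, and the para formyl group lowers the hydridic character of the ether C–H bond, which may erode the discrimination between the enantiotopic hydrogens. The fallback masks the aldehyde before the diazo group is introduced. It sets out from 3, which with trimethyl orthoformate and catalytic pyridinium p-toluenesulfonate in MeOH at rt should give the aryl dimethyl acetal F1. Coupling of F1 with 4 under the conditions of step 2 gives the acetal diazo ester F2, and insertion with Rh2(R-PTTL)4 in toluene at low temperature gives the cis acetal ester F3. Pyridinium p-toluenesulfonate in acetone/water at rt then unmasks the aldehyde, and the fallback comes back to the route at 6.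

Step 6. Addition of the boron enolate to the electron-rich, weakly electrophilic aldehyde may be slow, and retro-aldol cleavage or epimerisation at the acidic α-aryl centre may occur during the oxidative work-up. The fallback changes auxiliary and enolate metal to a titanium-mediated thiazolidinethione aldol (Crimmins variant), which needs no peroxide work-up. It sets out from 8, which is coupled with commercial (S)-4-benzyl-1,3-thiazolidine-2-thione (DCC, catalytic DMAP, CH2Cl2) to the arylacetyl thiazolidinethione F4. Enolisation of F4 with TiCl4 (1.05 equiv), iPr2NEt (1.1 equiv) and N-methyl-2-pyrrolidinone (1 equiv) in CH2Cl2, then addition of 7 at −78 °C, should give the Evans-syn thione aldol adduct F5. LiBH4/MeOH in THF removes the readily displaced auxiliary and reduces the ester, and the fallback comes back to the route at 15.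

Step 7. Under the basic hydride conditions the β-hydroxy imide may fragment by retro-aldol or epimerise at the α-aryl centre before hydride delivery, or hydride may attack the endocyclic oxazolidinone carbonyl. The fallback blocks the retro-aldol pathway by O-silylation. It sets out from 14, which with TESOTf and 2,6-lutidine in CH2Cl2 at −78 °C gives the triethylsilyl ether imide F6. LiBH4/MeOH in THF then gives the triethylsilyl ether diol F7, and TBAF in THF at 0 °C removes the silyl group, so the fallback comes back to the route at 15.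

**Further compounds**

F1 | step 3 | 4-{[4-(benzyloxy)-3-methoxybenzyl]oxy}-3-iodo-5-methoxybenzaldehyde dimethyl acetal | COc1cc(C(OC)OC)cc(I)c1OCc1ccc(OCc2ccccc2)c(OC)c1
F2 | step 3 | ethyl 2-diazo-2-(2-{[4-(benzyloxy)-3-methoxybenzyl]oxy}-5-(dimethoxymethyl)-3-methoxyphenyl)acetate | CCOC(=O)C(=[N+]=[N-])c1cc(C(OC)OC)cc(OC)c1OCc1ccc(OCc2ccccc2)c(OC)c1
F3 | step 3 | ethyl (2S,3R)-2-[4-(benzyloxy)-3-methoxyphenyl]-5-(dimethoxymethyl)-7-methoxy-2,3-dihydro-1-benzofuran-3-carboxylate (cis) | COc1cc([C@H]2Oc3c(OC)cc(C(OC)OC)cc3[C@H]2C(=O)OCC)ccc1OCc1ccccc1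
F4 | step 6 | 1-[(4S)-4-benzyl-2-thioxo-1,3-thiazolidin-3-yl]-2-[4-(benzyloxy)-3-methoxyphenyl]ethan-1-one | COc1cc(CC(=O)N2C(=S)SC[C@@H]2Cc2ccccc2)ccc1OCc1ccccc1
F5 | step 6 | ethyl (2S,3S)-2-[4-(benzyloxy)-3-methoxyphenyl]-5-{(1S,2S)-3-[(4S)-4-benzyl-2-thioxo-1,3-thiazolidin-3-yl]-2-[4-(benzyloxy)-3-methoxyphenyl]-1-hydroxy-3-oxopropyl}-7-methoxy-2,3-dihydro-1-benzofuran-3-carboxylate | COc1cc([C@H]2Oc3c(OC)cc([C@@H](O)[C@@H](C(=O)N4C(=S)SC[C@@H]4Cc4ccccc4)c4ccc(OCc5ccccc5)c(OC)c4)cc3[C@@H]2C(=O)OCC)ccc1OCc1ccccc1
F6 | step 7 | triethylsilyl ether of aldol adduct 14 at the secondary carbinol | COc1cc([C@H]2Oc3c(OC)cc([C@@H](O[Si](CC)(CC)CC)[C@@H](C(=O)N4C(=O)OC[C@@H]4Cc4ccccc4)c4ccc(OCc5ccccc5)c(OC)c4)cc3[C@@H]2C(=O)OCC)ccc1OCc1ccccc1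
F7 | step 7 | triethylsilyl ether of 15 at the secondary carbinol | COc1cc([C@H]2Oc3c(OC)cc([C@@H](O[Si](CC)(CC)CC)[C@@H](CO)c4ccc(OCc5ccccc5)c(OC)c4)cc3[C@@H]2CO)ccc1OCc1ccccc1
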